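**Plan**

1. Ring numbering used throughout: O1–O2–C3(OMe)(C16 chain)–C4H2–C5H2–C6H(CH2CO2H). Retrosynthetic cuts, in order: the methyl ester; the C(sp)–C(sp2) bond of the enyne (the diene chain leaves as (E)-1-iodoundeca-1,10-diene); the two ring hydrogens at C4/C5 (back to a C4=C5 alkene); then, in one operation, the ring bond C3–C4 and the O2–C3 bond.
2. Enabling feature: C3 is the ketal carbon of the 1,2-dioxane, bonded to the ring peroxide oxygen O2 and to an exocyclic OMe. One more methoxy group makes it an ortho ester, a latent methoxy(peroxy)carbenium ion. Its neighbour C4 is an unsubstituted CH2 that can arrive as the silicon-bearing carbon of a (Z)-vinylsilane held by the tether C5–C6–O1–O2.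
3. Forward: a C6 hydroperoxide fragment and the ortho ester of the side-chain acid are joined at the fully substituted carbon C3, and the same flask closes the only ring (a 3,6-dihydro-1,2-dioxine) by C3–C4 bond formation. Diimide then saturates C4=C5, the alkyne is unmasked, the diene chain is attached by Sonogashira coupling and the ester is hydrolysed.
4. Stereochemistry: C6 comes from a catalyst-controlled asymmetric conjugate peroxidation of an enal. C3 is set in the ring closure relative to C6 under anomeric control (OMe axial, both carbon substituents equatorial). The temporary (Z)-vinylsilane comes from a syn semi-hydrogenation and the (E)-alkene of the chain from a Takai olefination.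

Key step: step 8

Assumption: the (R)-configured diarylprolinol silyl ether is taken to deliver the peroxide oxygen to the face of the enal anti to its diarylsiloxymethyl group (the usual sense for this catalyst class), which corresponds to (3R) in 8; the enantiomeric catalyst would be used if the sense were found reversed.

**Route**

Step 1
Reactants: 1 3-(trimethylsilyl)prop-2-yn-1-ol
Product: 2 (Z)-3-(trimethylsilyl)prop-2-en-1-ol
Conditions: H2 (1 atm), nickel boride Ni2B (P-2, from Ni(OAc)2·4H2O and NaBH4), ethylenediamine, EtOH, rt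
Reagents that add atoms: none
Why: P-2 nickel boride semi-hydrogenation adds H2 syn to the silylalkyne and should stop at the (Z)-vinylsilane.

Step 2
Reactants: 2 (Z)-3-(trimethylsilyl)prop-2-en-1-ol
Product: 4 (2E,4Z)-5-(trimethylsilyl)penta-2,4-dienal, via (Z)-3-(trimethylsilyl)prop-2-enal 3 (not isolated)
Conditions: MnO2 (activated, excess), Ph3P=CHCHO (1.1 equiv), CH2Cl2, rt
Reagents that add atoms: (formylmethylene)triphenylphosphorane O=CC=P(c1ccccc1)(c1ccccc1)c1ccccc1
Why: Allylic oxidation with MnO2 followed in the same flask by Wittig olefination with the stabilised ylide should give the new C2=C3 bond E, and trapping the Z-configured silyl enal as it forms limits its isomerisation.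

Step 3
Reactants: 5 2,3-dimethylbut-2-ene
Product: 7 2-hydroperoxy-2-methoxypropane, via acetone O-oxide 6 (not isolated)
Conditions: O3, CH2Cl2/MeOH, −78 °C; then N2 purge
Reagents that add atoms: ozone [O-][O+]=O; methanol CO
Why: Ozonolysis in methanol (Criegee mechanism): the carbonyl oxide 6 is trapped by methanol as the α-methoxy hydroperoxide, a protected form of hydrogen peroxide.

Step 4
Reactants: 4 (2E,4Z)-5-(trimethylsilyl)penta-2,4-dienal; 7 2-hydroperoxy-2-methoxypropane
Product: 8 (3R,4Z)-3-[(2-methoxypropan-2-yl)peroxy]-5-(trimethylsilyl)pent-4-enal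
Conditions: (R)-2-[diphenyl(trimethylsilyloxy)methyl]pyrrolidine (10 mol%), PhCO2H (10 mol%), 7 (2 equiv), toluene, 0 °C
Reagents that add atoms: none
Why: Iminium-catalysed enantioselective conjugate peroxidation (oxa-Michael addition of a hydroperoxide to an enal): the catalyst shields one face of the activated enal so that the peroxide oxygen adds to C3 from the open face and sets (3R), the bulky silyl group at C5 disfavours 1,6-addition, and the acid co-catalyst protonates the enamine before it can close to an epoxide.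

Step 5
Reactants: 8 (3R,4Z)-3-[(2-methoxypropan-2-yl)peroxy]-5-(trimethylsilyl)pent-4-enal
Product: 10 methyl (3R,4Z)-3-[(2-methoxypropan-2-yl)peroxy]-5-(trimethylsilyl)pent-4-enoate, via carboxylic acid 9 (not isolated)
Conditions: NaClO2, NaH2PO4, 2-methylbut-2-ene, t-BuOH/H2O, 0 °C; then TMSCHN2, PhMe/MeOH, 0 °C
Reagents that add atoms: sodium chlorite [Na+].[O-]Cl=O; (trimethylsilyl)diazomethane C[Si](C)(C)C=[N+]=[N-]
Why: Pinnick oxidation converts the aldehyde into the acid under buffered conditions that should leave the peroxyketal, the vinylsilane and the C3 centre untouched, and the crude acid is methylated without base, which avoids β-elimination of the peroxide.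

Step 6
Reactants: 10 methyl (3R,4Z)-3-[(2-methoxypropan-2-yl)peroxy]-5-(trimethylsilyl)pent-4-enoate
Product: 11 methyl (3R,4Z)-3-hydroperoxy-5-(trimethylsilyl)pent-4-enoate
Conditions: AcOH/THF/H2O (3:1:1), rt
Reagents that add atoms: none
Why: Mild acid hydrolysis of the monoperoxyketal (a standard hydroperoxide protecting group) frees the hydroperoxide without breaking the C3–O bond, so the stereocentre is kept.

Step 7
Reactants: 12 ethynyltriisopropylsilane; 13 4-bromo-1,1,1-trimethoxybutane
Product: 15 triisopropyl(6,6,6-trimethoxyhex-1-yn-1-yl)silane, via lithium acetylide 14 (not isolated)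
Conditions: n-BuLi, THF, −78 °C; then 13, DMPU, −78 °C to rt
Reagents that add atoms: none
Why: SN2 alkylation of a lithium acetylide by a primary bromide; the ortho ester is inert to the basic conditions.

Step 8
Reactants: 11 methyl (3R,4Z)-3-hydroperoxy-5-(trimethylsilyl)pent-4-enoate; 15 triisopropyl(6,6,6-trimethoxyhex-1-yn-1-yl)silane
Product: 18 methyl 2-[(3R,6R)-3-methoxy-3-[5-(triisopropylsilyl)pent-4-yn-1-yl]-3,6-dihydro-1,2-dioxin-6-yl]acetate, via mixed peroxy ortho ester 16 (not isolated), via methoxy(peroxy)carbenium triflate 17 (not isolated)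
Conditions: 15 (2 equiv), PPTS (5 mol%), 5 Å MS, CH2Cl2, 0 °C to rt; then TMSOTf (20 mol%), 2,6-di-tert-butyl-4-methylpyridine (20 mol%), −78 to −20 °C; aq. NaHCO3
Reagents that add atoms: none
Why: Proposed new method: acid-catalysed exchange of one methoxy group of ortho ester 15 for the hydroperoxide 11 gives the mixed peroxy ortho ester 16, which TMSOTf ionises (loss of MeOSiMe3) to the methoxy(peroxy)carbenium ion 17; the tethered (Z)-vinylsilane attacks this cation through its silicon-bearing carbon (ipso attack with β-silyl stabilisation) and then loses the silyl group, which regenerates TMSOTf and forms the C3–C4 bond. The closest known reaction types are the acetal-initiated, vinylsilane-terminated oxocarbenium cyclisation that gives 5,6-dihydro-2H-pyrans and the Lewis acid-mediated C–C bond formation of peroxycarbenium ions with allylsilanes and silyl enol ethers; new here are the ortho ester oxidation level of the electrophile and the O–O bond inside the tether. The 3,6-dihydro-1,2-dioxine ring closes in the 6-endo-trig mode, which only the Z geometry of the vinylsilane allows and which leaves the ring double bond at C4=C5. C6 is already fixed in 11, and C3 is controlled by C6 together with the anomeric effect: a chair-like transition state with the C6 arm pseudoequatorial, and reversible ionisation of the exocyclic OMe of the product under TMSOTf, should lead to the isomer with OMe pseudoaxial (cis to the C6 arm) and the alkynyl chain pseudoequatorial, which is (3R,6R). The step needs C–OMe ionisation to win over O–O heterolysis (Hock or Criegee fragmentation) and over ionisation of the allylic C6–O bond, and the vinylsilane to win over the silylalkyne as π-nucleophile; a silyl triflate at low temperature (which ionises peroxyketals at carbon), the poor leaving ability of the alkylperoxy oxygen, the six-membered endo transition state, and the bulk and lower nucleophilicity of the TIPS-capped alkyne should secure this.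

Step 9
Reactants: 18 methyl 2-[(3R,6R)-3-methoxy-3-[5-(triisopropylsilyl)pent-4-yn-1-yl]-3,6-dihydro-1,2-dioxin-6-yl]acetate
Product: 19 methyl 2-[(3R,6S)-3-methoxy-3-[5-(triisopropylsilyl)pent-4-yn-1-yl]-1,2-dioxan-6-yl]acetate
Conditions: KO2CN=NCO2K (excess, in portions), AcOH, MeOH/CH2Cl2, 0 °C to rt
Reagents that add atoms: none
Why: Diimide reduction transfers H2 syn to the cis-disubstituted ring alkene without cleaving the O–O bond and is strongly slowed by steric bulk, so the TIPS-capped alkyne should be spared; no stereocentre is touched (the change of the C6 descriptor from R to S is a priority change only).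

Step 10
Reactants: 19 methyl 2-[(3R,6S)-3-methoxy-3-[5-(triisopropylsilyl)pent-4-yn-1-yl]-1,2-dioxan-6-yl]acetate
Product: 20 methyl 2-[(3R,6S)-3-methoxy-3-(pent-4-yn-1-yl)-1,2-dioxan-6-yl]acetate
Conditions: TBAF/AcOH (1:1), THF, 0 °C to rt
Reagents that add atoms: none
Why: Fluoride-induced C(sp)–Si cleavage; buffering with acetic acid keeps the medium too weakly basic for retro-oxa-Michael opening of the β-peroxy ester.

Step 11
Reactants: 21 undec-10-enal
Product: 22 (E)-1-iodoundeca-1,10-diene
Conditions: CrCl2, CHI3, THF, 0 °C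
Reagents that add atoms: iodoform IC(I)I
Why: Takai olefination should give the (E)-vinyl iodide selectively and leaves the terminal alkene alone.

Step 12
Reactants: 20 methyl 2-[(3R,6S)-3-methoxy-3-(pent-4-yn-1-yl)-1,2-dioxan-6-yl]acetate; 22 (E)-1-iodoundeca-1,10-diene
Product: 23 methyl 2-[(3R,6S)-3-[(6E)-hexadeca-6,15-dien-4-yn-1-yl]-3-methoxy-1,2-dioxan-6-yl]acetate
Conditions: Pd(PPh3)4 (zerovalent palladium, 5 mol%), CuI (10 mol%), i-Pr2NH, THF, rt
Reagents that add atoms: none
Why: Sonogashira coupling joins the terminal alkyne and the vinyl iodide with retention of the E geometry; dialkyl peroxides of this kind should tolerate zerovalent palladium/CuI coupling at room temperature.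

Step 13
Reactants: 23 methyl 2-[(3R,6S)-3-[(6E)-hexadeca-6,15-dien-4-yn-1-yl]-3-methoxy-1,2-dioxan-6-yl]acetate
Product: 25 2-[(3R,6S)-3-[(6E)-hexadeca-6,15-dien-4-yn-1-yl]-3-methoxy-1,2-dioxan-6-yl]acetic acid, via lithium carboxylate 24 (not isolated)
Conditions: LiOH, THF/H2O (3:1), 0 °C; then aq. HCl to pH 4
Reagents that add atoms: lithium hydroxide [Li+].[OH-]
Why: Saponification by acyl–oxygen cleavage; at 0 °C hydroxide attack at the ester carbonyl should be faster than α-deprotonation, and the carboxylate once formed resists E1cB loss of the peroxide, so C6 is not scrambled.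

**Compound list**

1 | 3-(trimethylsilyl)prop-2-yn-1-ol | C[Si](C)(C)C#CCO | starting material
2 | (Z)-3-(trimethylsilyl)prop-2-en-1-ol | C[Si](C)(C)/C=C\CO | intermediate
3 | (Z)-3-(trimethylsilyl)prop-2-enal | C[Si](C)(C)/C=C\C=O | intermediate (not isolated)
4 | (2E,4Z)-5-(trimethylsilyl)penta-2,4-dienal | C[Si](C)(C)/C=C\C=C\C=O | intermediate
5 | 2,3-dimethylbut-2-ene | CC(C)=C(C)C | starting material
6 | acetone O-oxide | CC(C)=[O+][O-] | intermediate (not isolated)
7 | 2-hydroperoxy-2-methoxypropane | COC(C)(C)OO | intermediate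
8 | (3R,4Z)-3-[(2-methoxypropan-2-yl)peroxy]-5-(trimethylsilyl)pent-4-enal | C[Si](C)(C)/C=C\[C@@H](CC=O)OOC(C)(C)OC | intermediate
9 | (3R,4Z)-3-[(2-methoxypropan-2-yl)peroxy]-5-(trimethylsilyl)pent-4-enoic acid | C[Si](C)(C)/C=C\[C@@H](CC(=O)O)OOC(C)(C)OC | intermediate (not isolated)
10 | methyl (3R,4Z)-3-[(2-methoxypropan-2-yl)peroxy]-5-(trimethylsilyl)pent-4-enoate | C[Si](C)(C)/C=C\[C@@H](CC(=O)OC)OOC(C)(C)OC | intermediate
11 | methyl (3R,4Z)-3-hydroperoxy-5-(trimethylsilyl)pent-4-enoate | C[Si](C)(C)/C=C\[C@@H](CC(=O)OC)OO | intermediate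
12 | ethynyltriisopropylsilane | C#C[Si](C(C)C)(C(C)C)C(C)C | starting material
13 | 4-bromo-1,1,1-trimethoxybutane (trimethyl 4-bromoorthobutyrate) | COC(OC)(OC)CCCBr | starting material
14 | lithium (triisopropylsilyl)acetylide | [Li]C#C[Si](C(C)C)(C(C)C)C(C)C | intermediate (not isolated)
15 | triisopropyl(6,6,6-trimethoxyhex-1-yn-1-yl)silane | COC(OC)(OC)CCCC#C[Si](C(C)C)(C(C)C)C(C)C | intermediate
16 | methyl (3R,4Z)-3-{[1,1-dimethoxy-6-(triisopropylsilyl)hex-5-yn-1-yl]peroxy}-5-(trimethylsilyl)pent-4-enoate (mixed peroxy ortho ester) | COC(OC)(CCCC#C[Si](C(C)C)(C(C)C)C(C)C)OO[C@H](CC(=O)OC)/C=C\[Si](C)(C)C | intermediate (not isolated)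
17 | methoxy(peroxy)carbenium triflate formed from 16 by loss of one methoxy group | C[O+]=C(CCCC#C[Si](C(C)C)(C(C)C)C(C)C)OO[C@H](CC(=O)OC)/C=C\[Si](C)(C)C.[O-]S(=O)(=O)C(F)(F)F | intermediate (not isolated)
18 | methyl 2-[(3R,6R)-3-methoxy-3-[5-(triisopropylsilyl)pent-4-yn-1-yl]-3,6-dihydro-1,2-dioxin-6-yl]acetate | CC(C)[Si](C(C)C)(C(C)C)C#CCCC[C@]1(OC)C=C[C@@H](CC(=O)OC)OO1 | intermediate
19 | methyl 2-[(3R,6S)-3-methoxy-3-[5-(triisopropylsilyl)pent-4-yn-1-yl]-1,2-dioxan-6-yl]acetate | CC(C)[Si](C(C)C)(C(C)C)C#CCCC[C@]1(OC)CC[C@@H](CC(=O)OC)OO1 | intermediate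
20 | methyl 2-[(3R,6S)-3-methoxy-3-(pent-4-yn-1-yl)-1,2-dioxan-6-yl]acetate | C#CCCC[C@]1(OC)CC[C@@H](CC(=O)OC)OO1 | intermediate
21 | undec-10-enal | C=CCCCCCCCCC=O | starting material
22 | (E)-1-iodoundeca-1,10-diene | C=CCCCCCCC/C=C/I | intermediate
23 | methyl 2-[(3R,6S)-3-[(6E)-hexadeca-6,15-dien-4-yn-1-yl]-3-methoxy-1,2-dioxan-6-yl]acetate | C=CCCCCCCC/C=C/C#CCCC[C@]1(OC)CC[C@@H](CC(=O)OC)OO1 | intermediate
24 | lithium 2-[(3R,6S)-3-[(6E)-hexadeca-6,15-dien-4-yn-1-yl]-3-methoxy-1,2-dioxan-6-yl]acetate | C=CCCCCCCC/C=C/C#CCCC[C@]1(OC)CC[C@@H](CC(=O)[O-])OO1.[Li+] | intermediate (not isolated)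
25 | 2-[(3R,6S)-3-[(6E)-hexadeca-6,15-dien-4-yn-1-yl]-3-methoxy-1,2-dioxan-6-yl]acetic acid | C=CCCCCCCC/C=C/C#CCCC[C@]1(OC)CC[C@@H](CC(=O)O)OO1 | target

**Step count and risks**

Total steps: 13. Longest linear sequence: 10 steps (1, 2, 4, 5, 6, 8, 9, 10, 12, 13).

Steps most likely to fail:

1. Step 8. What may go wrong: ionisation at the wrong bond (O–O heterolysis with fragmentation of the mixed peroxy ortho ester, loss of the peroxide from C3, or ionisation of the allylic C6–O bond), capture of the cation by the vinylsilane that is too slow, protodesilylation of the vinylsilane, or incomplete anomeric control at C3. The last of these would be corrected by acid equilibration of the ketal centre in methanol after step 9. Fallback (ring closure by known C–O chemistry instead of C–C bond formation): it sets out from lithium acetylide 14 (made from 12 as in step 7) and comes back to the route at 19.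
   - Alkylation of 14 with 1-bromo-3-chloropropane (THF/DMPU) should give (5-chloropent-1-yn-1-yl)triisopropylsilane F1.
   - Its Grignard reagent [5-(triisopropylsilyl)pent-4-yn-1-yl]magnesium chloride F2 (Mg, THF) is added to N-methoxy-N-methylpent-4-enamide to give the ketone 10-(triisopropylsilyl)dec-1-en-9-yn-5-one F3.
   - Cross-metathesis of F3 with crotonaldehyde (second-generation Grubbs catalyst, CH2Cl2, 40 °C) gives (2E)-6-oxo-11-(triisopropylsilyl)undec-2-en-10-ynal F4.
   - The conjugate peroxidation of step 4 (same catalyst, 7) gives (3S)-3-[(2-methoxypropan-2-yl)peroxy]-6-oxo-11-(triisopropylsilyl)undec-10-ynal F5, with the same spatial arrangement as 8.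
   - Pinnick oxidation gives (3S)-3-[(2-methoxypropan-2-yl)peroxy]-6-oxo-11-(triisopropylsilyl)undec-10-ynoic acid F6, and TMSCHN2 gives methyl (3S)-3-[(2-methoxypropan-2-yl)peroxy]-6-oxo-11-(triisopropylsilyl)undec-10-ynoate F7.
   - Camphorsulfonic acid in methanol removes the peroxyketal to give methyl (3S)-3-hydroperoxy-6-oxo-11-(triisopropylsilyl)undec-10-ynoate F8. This closes onto the ketone to the cyclic peroxy hemiketal methyl 2-[(6S)-3-hydroxy-3-[5-(triisopropylsilyl)pent-4-yn-1-yl]-1,2-dioxan-6-yl]acetate F9, which the same medium converts into the methyl peroxyketal 19 under anomeric control.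

2. Step 4. What may go wrong: conjugate addition at the remote carbon of the dienal (1,6-addition), Z-to-E isomerisation of the vinylsilane in the activated dienal, closure of the enamine to an epoxide, or low facial selectivity. Fallback (the alkene geometry is set after the peroxidation instead of before): it sets out from 1 and comes back to the route at 10.
   - MnO2 oxidation of 1 gives 3-(trimethylsilyl)prop-2-ynal F10.
   - Wittig olefination with Ph3P=CHCHO gives (2E)-5-(trimethylsilyl)pent-2-en-4-ynal F11, whose silylalkyne has no geometry to lose.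
   - The peroxidation of step 4 (same catalyst, 7) gives (3R)-3-[(2-methoxypropan-2-yl)peroxy]-5-(trimethylsilyl)pent-4-ynal F12.
   - Pinnick oxidation gives (3R)-3-[(2-methoxypropan-2-yl)peroxy]-5-(trimethylsilyl)pent-4-ynoic acid F13, and TMSCHN2 gives methyl (3R)-3-[(2-methoxypropan-2-yl)peroxy]-5-(trimethylsilyl)pent-4-ynoate F14.
   - Syn semi-reduction of the silylalkyne of F14 with diimide (KO2CN=NCO2K, AcOH), which leaves the O–O bond intact, gives 10.

3. Step 9. What may go wrong: slow reduction of the hindered ring alkene next to the fully substituted C3, with competing reduction of the silylalkyne once a large excess of diimide is used. Fallback (the alkyne is introduced after the reduction): it sets out from 11 and 13 and comes back to the route at 19.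
   - The annulation of step 8, run with ortho ester 13 in place of 15, gives methyl 2-[(3R,6R)-3-(3-bromopropyl)-3-methoxy-3,6-dihydro-1,2-dioxin-6-yl]acetate F15, which carries no alkyne.
   - Diimide in large excess then gives methyl 2-[(3S,6S)-3-(3-bromopropyl)-3-methoxy-1,2-dioxan-6-yl]acetate F16 (same spatial arrangement as 19; the C3 descriptor changes because of the bromine).
   - Sonogashira-type coupling of the unactivated primary bromide F16 with 12 ([(η3-C3H5)PdCl]2, 1,3-bis(1-adamantyl)imidazolium chloride, CuI, Cs2CO3, DMF/Et2O, 45 °C) gives 19.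

**Further compounds**

F1 | step 8 | (5-chloropent-1-yn-1-yl)triisopropylsilane | CC(C)[Si](C(C)C)(C(C)C)C#CCCCCl
F2 | step 8 | [5-(triisopropylsilyl)pent-4-yn-1-yl]magnesium chloride | CC(C)[Si](C(C)C)(C(C)C)C#CCCC[Mg]Cl
F3 | step 8 | 10-(triisopropylsilyl)dec-1-en-9-yn-5-one | CC(C)[Si](C(C)C)(C(C)C)C#CCCCC(=O)CCC=C
F4 | step 8 | (2E)-6-oxo-11-(triisopropylsilyl)undec-2-en-10-ynal | CC(C)[Si](C(C)C)(C(C)C)C#CCCCC(=O)CC/C=C/C=O
F5 | step 8 | (3S)-3-[(2-methoxypropan-2-yl)peroxy]-6-oxo-11-(triisopropylsilyl)undec-10-ynal | CC(C)[Si](C(C)C)(C(C)C)C#CCCCC(=O)CC[C@@H](CC=O)OOC(C)(C)OC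
F6 | step 8 | (3S)-3-[(2-methoxypropan-2-yl)peroxy]-6-oxo-11-(triisopropylsilyl)undec-10-ynoic acid | CC(C)[Si](C(C)C)(C(C)C)C#CCCCC(=O)CC[C@@H](CC(=O)O)OOC(C)(C)OC
F7 | step 8 | methyl (3S)-3-[(2-methoxypropan-2-yl)peroxy]-6-oxo-11-(triisopropylsilyl)undec-10-ynoate | CC(C)[Si](C(C)C)(C(C)C)C#CCCCC(=O)CC[C@@H](CC(=O)OC)OOC(C)(C)OC
F8 | step 8 | methyl (3S)-3-hydroperoxy-6-oxo-11-(triisopropylsilyl)undec-10-ynoate | CC(C)[Si](C(C)C)(C(C)C)C#CCCCC(=O)CC[C@@H](CC(=O)OC)OO
F9 | step 8 | methyl 2-[(6S)-3-hydroxy-3-[5-(triisopropylsilyl)pent-4-yn-1-yl]-1,2-dioxan-6-yl]acetate | CC(C)[Si](C(C)C)(C(C)C)C#CCCCC1(O)CC[C@@H](CC(=O)OC)OO1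
F10 | step 4 | 3-(trimethylsilyl)prop-2-ynal | C[Si](C)(C)C#CC=O
F11 | step 4 | (2E)-5-(trimethylsilyl)pent-2-en-4-ynal | C[Si](C)(C)C#C/C=C/C=O
F12 | step 4 | (3R)-3-[(2-methoxypropan-2-yl)peroxy]-5-(trimethylsilyl)pent-4-ynal | C[Si](C)(C)C#C[C@@H](CC=O)OOC(C)(C)OC
F13 | step 4 | (3R)-3-[(2-methoxypropan-2-yl)peroxy]-5-(trimethylsilyl)pent-4-ynoic acid | C[Si](C)(C)C#C[C@@H](CC(=O)O)OOC(C)(C)OC
F14 | step 4 | methyl (3R)-3-[(2-methoxypropan-2-yl)peroxy]-5-(trimethylsilyl)pent-4-ynoate | C[Si](C)(C)C#C[C@@H](CC(=O)OC)OOC(C)(C)OC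
F15 | step 9 | methyl 2-[(3R,6R)-3-(3-bromopropyl)-3-methoxy-3,6-dihydro-1,2-dioxin-6-yl]acetate | BrCCC[C@]1(OC)C=C[C@@H](CC(=O)OC)OO1
F16 | step 9 | methyl 2-[(3S,6S)-3-(3-bromopropyl)-3-methoxy-1,2-dioxan-6-yl]acetate | BrCCC[C@]1(OC)CC[C@@H](CC(=O)OC)OO1
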